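**Analysis of the target**

Gentiside C (19) is (S)-14-methylhexadecyl 2,3-dihydroxybenzoate: a catechol-type benzoate, which is the only ring, esterified with a seventeen-carbon anteiso alcohol. No ring has to be built and the chain has no branch other than the methyl group on C14. The single stereocentre, C14, carries hydrogen, a methyl group, the ethyl terminus C15–C16 and the run C1–C13, and it lies thirteen methylene groups from the nearest heteroatom. Because nothing is attached to C14 or its neighbours, no reagent acting on the saturated chain can tell methyl from ethyl, and the centre cannot be corrected once it is set; this is the real difficulty. The sensitive part is the 2,3-dihydroxybenzoate: the free catechol oxidises readily in base and binds metals, so the ester is made last from O-protected acid and unmasked under neutral conditions. The plan rests on the fact that C14, with its methyl group and long chain, has the substitution pattern of the beta-carbon of geranial. If C16 is carried for a while as a formyl group, C14=C15 is the double bond of a beta-methyl enal, and the methyl/ethyl problem becomes one of E alkene geometry and the facial selectivity of a flavin-dependent ene-reductase.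

**Retrosynthetic reasoning**

Ester bond. The acyl C–O bond of 19 is cut first, giving the chiral alcohol 14 and the aromatic acid. The catechol is carried as its dibenzyl ether, so the direct precursor is 18 and the acid partner is 17, made from 15 through the perbenzylated ester 16. Benzyl ethers are chosen because the chain of 18 has no alkene, so the last step can be a neutral hydrogenolysis that leaves the ester and the stereocentre alone. This cut places the whole stereochemical problem in a simple C17 alcohol.

C16 methyl from a formyl group. Alcohol 14 has no function near C14, so one is introduced in the retrosynthetic sense: C16 is raised to the aldehyde level, which leads to hydroxy aldehyde 12. Forwards, hydrazone 13 forms and is decomposed by base (Wolff–Kishner). The stereocentre of 12 is beta to the carbonyl carbon, so neither enolisation of the aldehyde nor tautomerism of 13 can reach it. The gain is an activating group exactly two carbons from C14.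

Key disconnection, the C14–H and C15–H bonds. Removing these two hydrogens from 12 gives the E-enal 11, a long-chain homologue of the terpenoid beta-methyl enals on which ene-reductases are established. The forward reaction must deliver hydride to one face of C14, protonate C15, leave the carbonyl group alone and not scramble the alkene geometry beforehand. The C1 hydroxyl is left free in 11 and 12, since it makes the substrate a little more polar and needs no protection in any later step.

Enal from allylic alcohol. Enal 11 is taken back to diol 10. A mild heterogeneous allylic oxidation distinguishes the allylic C16 hydroxyl from the saturated C1 hydroxyl, so the isomerisation-prone enal is made immediately before use and no deprotection follows it. Diol 10 comes from silyl ether 9 by fluoride cleavage.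

Trisubstituted alkene. In 9 the C14–CH3 and C15–C16 bonds are cut together, back to terminal alkyne 6. Forwards, zirconium-catalysed syn methylalumination gives alkenylalane 7 with aluminium on the terminal carbon, and the aluminate 8 is hydroxymethylated with a one-carbon electrophile. This is the only place where the alkene geometry is decided, and syn addition fixes it as E. A carbonyl olefination of a methyl ketone would give E/Z mixtures, which is why the cut is made here.

C12–C13 bond. Alkyne 6 is cut between C12 and C13 into bromide 2 and a propargyl anion, for which the lithiated silylpropyne 4 (from 3) stands. The silyl group blocks the acetylenic position and is removed from 5 by mild methanolysis. Bromide 2 is the silyl ether of the commercial even-numbered bromo alcohol 1, and the odd carbon count is supplied by the three-carbon unit.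

**Alternatives that were turned down**

Alternative 1: lithiation–borylation across C13–C14.
- Disconnection and key step: the cut is at C13–C14. Ethyl 2,4,6-triisopropylbenzoate A3 is lithiated alpha to oxygen with an alkyllithium base and a stoichiometric chiral diamine. The resulting carbanion adds to the primary boronic ester tert-butyldimethyl{[13-(4,4,5,5-tetramethyl-1,3,2-dioxaborolan-2-yl)tridecyl]oxy}silane A2. The boronate complex rearranges with 1,2-migration of the tridecyl group from boron to carbon and loss of the benzoate. This gives the secondary boronic ester (R)-tert-butyldimethyl{[14-(4,4,5,5-tetramethyl-1,3,2-dioxaborolan-2-yl)pentadecyl]oxy}silane A1.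
- In its favour: the configuration is set by the reagent alone, the reaction class is well established on unfunctionalised primary alkyl boronic esters such as A2, and either enantiomer is available by choice of diamine. On predictability for a greasy substrate it is stronger than an enzymatic reduction whose substrate tolerance must be found by screening.
- Against it: the C–B bond of A1 must still become the C14–C15 bond (vinylation with retention and hydrogenation, or a second homologation), so three operations are spent at C14. It needs cryogenic organolithium chemistry and a full equivalent of chiral ligand, and the hindered acid part of A3 is discarded. A2 also needs an odd-numbered C13 chain that has to be assembled first.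
- Comparison: the chosen route sets the centre with a catalytic amount of protein at ambient temperature from an achiral alkene. The methyl/ethyl distinction is encoded in an alkene geometry that syn carbometallation delivers reliably.

Alternative 2: mixed Kolbe coupling at C11–C12.
- Disconnection and key step: the cut is at C11–C12. (S)-4-Methylhexanoic acid A5 and the half-ester 12-methoxy-12-oxododecanoic acid A6 are electrolysed together at a platinum anode. Both carboxylates lose CO2 and the two primary radicals combine to methyl (S)-14-methylhexadecanoate A4, which ester reduction would convert into 14.
- In its favour: the stereocentre is bought from the chiral pool in A5 and lies two carbons from the radical centre, so it is untouched. It is the shortest of all the routes and clearly beats the chosen route on step count.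
- Against it: radical–radical coupling is statistical, so the symmetrical homodimers of A5 and of A6 accompany A4. The cheaper acid A6 must be used in excess, and three waxy long-chain products must be separated. The optical purity of the target is capped by that of commercial A5 or its precursor, which varies and cannot be upgraded in this oily series.
- Comparison: the chosen route is longer, but its enantiopurity is decided by a catalyst that can be screened or exchanged, either enantiomer is accessible, and every C–C bond is formed by a selective polar reaction.

Alternative 3: Claisen rearrangement with 1,3-chirality transfer.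
- Disconnection and key step: the cut is at C14–C15. The allyl vinyl ether tert-butyldimethyl{[(S,E)-12-(vinyloxy)pentadec-13-en-1-yl]oxy}silane A8 rearranges on heating through a chair transition state with the long chain equatorial. The C14–C15 bond forms, the C12–O bond breaks and the C12=C13 alkene appears as the E isomer, giving (S,E)-16-[(tert-butyldimethylsilyl)oxy]-3-methylhexadec-4-enal A7.
- In its favour: chirality transfer through such a chair is among the most dependable events in acyclic stereocontrol, only ordinary reagents are needed, and A7 has the same formylmethyl group as 12, so the endgame would be shared.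
- Against it: the rearrangement only relays chirality. The C12 carbinol of A8 must first be made enantiopure by an asymmetric step of its own, and both its optical purity and the E purity of its propenyl group limit the result. A metal-mediated vinyl exchange is needed to make A8, and the new C12=C13 alkene of A7 has no purpose and must be hydrogenated.
- Comparison: it is two to three steps longer than the chosen route, which creates the centre directly from an achiral enal in one catalytic step. Its transfer step is more predictable than an untested enzyme–substrate pair.

Key step: step 7

Assumption: the SMILES is read as S at C14, and the ene-reductase of step 7 is a purified OYE2-type enzyme (or an engineered relative) chosen by screening for the R aldehyde. Chain positions are given in target numbering (C1 = OCH2, C16 = chain end) unless a compound's own locants are used.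

**Route**

Step 1
Reactants: 1 12-bromododecan-1-ol
Product: 2 [(12-bromododecyl)oxy](tert-butyl)dimethylsilane
Conditions: TBSCl, imidazole, CH2Cl2, 0 °C to rt
Reagents that add atoms: tert-butyldimethylsilyl chloride, CC(C)(C)[Si](C)(C)Cl
Why: Silylation of a primary alcohol with a silyl chloride and imidazole is routine and the primary bromide is inert to it; the silyl ether masks the hydroxyl against the organolithium and organoaluminium reagents of steps 2 and 4.

Step 2
Reactants: 2 [(12-bromododecyl)oxy](tert-butyl)dimethylsilane; 3 1-(trimethylsilyl)propyne
Product: 5 tert-butyldimethyl{[15-(trimethylsilyl)pentadec-14-yn-1-yl]oxy}silane, via 3-lithio-1-(trimethylsilyl)propyne 4 (not isolated)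
Conditions: 3, n-BuLi, THF, −78 °C; then 2, DMPU, −78 °C to rt
Reagents that add atoms: none
Why: Deprotonation of 3 at the methyl group gives the silyl-stabilised propargyl anion 4, which should displace the primary bromide by SN2 through the carbon remote from silicon, the bulky silyl group disfavouring the allenyl mode. The new C12–C13 bond completes the C1–C15 chain.

Step 3
Reactants: 5 tert-butyldimethyl{[15-(trimethylsilyl)pentadec-14-yn-1-yl]oxy}silane
Product: 6 tert-butyldimethyl(pentadec-14-yn-1-yloxy)silane
Conditions: K2CO3 (cat.), MeOH/THF, rt
Reagents that add atoms: none
Why: Protodesilylation of an alkynylsilane by methoxide attack at silicon is fast under catalytic carbonate, while the primary tert-butyldimethylsilyl ether is stable to these conditions.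

Step 4
Reactants: 6 tert-butyldimethyl(pentadec-14-yn-1-yloxy)silane
Product: 9 (E)-16-[(tert-butyldimethylsilyl)oxy]-3-methylhexadec-2-en-1-ol, via (E)-alkenyldimethylalane 7 (not isolated), via lithium alkenyl(butyl)dimethylaluminate 8 (not isolated)
Conditions: AlMe3 (2.5 equiv), Cp2ZrCl2 (0.25 equiv), CH2Cl2, 0 °C to rt; evaporate; n-BuLi, THF/hexane, −78 °C; (CH2O)n, −78 °C to rt; aq KNaC4H4O6
Reagents that add atoms: trimethylaluminium, C[Al](C)C; formaldehyde (as paraformaldehyde), C=O
Why: Negishi zirconium-catalysed methylalumination adds methyl and aluminium syn across the terminal alkyne with aluminium on the terminal carbon, so the E geometry of the trisubstituted alkene is fixed here. Conversion of 7 into the aluminate 8 makes the alkenyl group nucleophilic enough to add to formaldehyde with retention of geometry, giving the allylic alcohol.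

Step 5
Reactants: 9 (E)-16-[(tert-butyldimethylsilyl)oxy]-3-methylhexadec-2-en-1-ol
Product: 10 (E)-3-methylhexadec-2-ene-1,16-diol
Conditions: TBAF, THF, 0 °C to rt
Reagents that add atoms: none
Why: Fluoride cleaves the Si–O bond without touching the allylic alcohol or the alkene; removing the silyl group before the oxidation avoids any deprotection in the presence of the enal.

Step 6
Reactants: 10 (E)-3-methylhexadec-2-ene-1,16-diol
Product: 11 (E)-16-hydroxy-3-methylhexadec-2-enal
Conditions: activated MnO2 (excess), CH2Cl2, rt, dark; filtration
Reagents that add atoms: none
Why: Activated MnO2 oxidises allylic alcohols selectively and leaves the saturated primary C1 hydroxyl untouched. The oxidation takes place on the solid under neutral conditions, so the E geometry should be kept, and the enal is obtained by filtration just before the enzymatic step.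

Step 7
Reactants: 11 (E)-16-hydroxy-3-methylhexadec-2-enal
Product: 12 (R)-16-hydroxy-3-methylhexadecanal
Conditions: purified ene-reductase (OYE2 type), NADP+ (cat.), glucose dehydrogenase, D-glucose, KH2PO4/K2HPO4 buffer pH 7.0 with MTBE as second phase, 30 °C
Reagents that add atoms: none
Why: The enal binds in the active site with its carbonyl oxygen hydrogen-bonded to the conserved histidine/asparagine pair, which polarises the C2=C3 bond; reduced FMN, regenerated by NADPH from the glucose/glucose dehydrogenase couple, transfers hydride from N5 to C3 (target C14) and a tyrosine hydroxyl protonates C2 (target C15) from the opposite face, a net anti addition of H2. The closest known reaction is the reduction of geranial to citronellal by this enzyme family; 11 is a homologue in which the prenyl tail is replaced by a longer saturated chain ending in a hydroxyl group. No ring is closed. The one new stereocentre, C3 of 12, is controlled by the enzyme alone: the binding mode decides which face of C3 lies over N5, and the E geometry places the methyl group and the long chain in defined positions, so an enzyme of the OYE2 type, which turns geranial into (R)-citronellal, should give (R)-12, and a homologue of the opposite preference would be recognised by chiral analysis of 12 and replaced. Three selectivities are needed: C=C over C=O reduction, secured by purified enzymes free of alcohol dehydrogenases; one enantioface, secured by the geometrically pure E-enal from syn carbometallation; and no E/Z isomerisation before reduction, secured by amine-free neutral buffer, feeding of 11 from the organic phase and short contact time. The second phase also supplies the lipophilic substrate and withdraws 12 from the enzyme. The new centre is beta to the aldehyde and cannot epimerise afterwards.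

Step 8
Reactants: 12 (R)-16-hydroxy-3-methylhexadecanal
Product: 14 (S)-14-methylhexadecan-1-ol, via hydrazone 13 (not isolated)
Conditions: N2H4·H2O (excess), diethylene glycol, 110 °C; then KOH, 195 °C with removal of H2O and excess N2H4
Reagents that add atoms: none
Why: Wolff–Kishner reduction in the Huang–Minlon manner: the hydrazone is formed first under neutral conditions with excess hydrazine to suppress azine and aldol formation, then base-induced tautomerisation and loss of N2 turn the formyl carbon into the C16 methyl group. The stereocentre is beta to the C=N carbon and takes no part; only its descriptor changes from R to S because the formyl-bearing branch becomes ethyl. The primary alcohol survives as its alkoxide.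

Step 9
Reactants: 15 2,3-dihydroxybenzoic acid
Product: 16 benzyl 2,3-bis(benzyloxy)benzoate
Conditions: BnBr (3.5 equiv), K2CO3, DMF, 60 °C
Reagents that add atoms: benzyl bromide, BrCc1ccccc1
Why: Williamson-type O-alkylation of the carboxylate and both phenoxides with excess benzyl bromide; exhaustive benzylation removes any question of selectivity between the three acidic sites.

Step 10
Reactants: 16 benzyl 2,3-bis(benzyloxy)benzoate
Product: 17 2,3-bis(benzyloxy)benzoic acid
Conditions: NaOH, MeOH/THF/H2O, 60 °C; then aq HCl
Reagents that add atoms: sodium hydroxide, [Na+].[OH-]
Why: Saponification cleaves only the benzyl ester, since aryl benzyl ethers are stable to aqueous hydroxide; acidification gives the free acid.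

Step 11
Reactants: 14 (S)-14-methylhexadecan-1-ol; 17 2,3-bis(benzyloxy)benzoic acid
Product: 18 (S)-14-methylhexadecyl 2,3-bis(benzyloxy)benzoate
Conditions: EDC·HCl, DMAP (cat.), CH2Cl2, 0 °C to rt
Reagents that add atoms: none
Why: Steglich esterification: the carbodiimide activates the acid as its O-acylisourea and DMAP transfers the acyl group to the primary alcohol. With both phenols benzylated there is no competing phenol acylation, and no stereocentre is touched.

Step 12
Reactants: 18 (S)-14-methylhexadecyl 2,3-bis(benzyloxy)benzoate
Product: 19 Gentiside C, (S)-14-methylhexadecyl 2,3-dihydroxybenzoate
Conditions: H2 (1 atm), Pd/C (10 wt% palladium metal on carbon), EtOAc/EtOH, rt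
Reagents that add atoms: none
Why: Hydrogenolysis of the two aryl benzyl ethers over Pd/C at neutral pH; the chain has no reducible group, the alkyl benzoate is not a benzylic ester and should survive, and the catechol is released without acid or base.

**Compound list**

1 | 12-bromododecan-1-ol | OCCCCCCCCCCCCBr | starting material
2 | [(12-bromododecyl)oxy](tert-butyl)dimethylsilane | CC(C)(C)[Si](C)(C)OCCCCCCCCCCCCBr | intermediate
3 | 1-(trimethylsilyl)propyne | CC#C[Si](C)(C)C | starting material
4 | 3-lithio-1-(trimethylsilyl)prop-1-yne | [Li]CC#C[Si](C)(C)C | intermediate
5 | tert-butyldimethyl{[15-(trimethylsilyl)pentadec-14-yn-1-yl]oxy}silane | C[Si](C)(C)C#CCCCCCCCCCCCCCO[Si](C)(C)C(C)(C)C | intermediate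
6 | tert-butyldimethyl(pentadec-14-yn-1-yloxy)silane | C#CCCCCCCCCCCCCCO[Si](C)(C)C(C)(C)C | intermediate
7 | {(E)-15-[(tert-butyldimethylsilyl)oxy]-2-methylpentadec-1-en-1-yl}dimethylalane | C[Al](C)/C=C(\C)CCCCCCCCCCCCCO[Si](C)(C)C(C)(C)C | intermediate
8 | lithium butyl{(E)-15-[(tert-butyldimethylsilyl)oxy]-2-methylpentadec-1-en-1-yl}dimethylaluminate | [Li+].CCCC[Al-](C)(C)/C=C(\C)CCCCCCCCCCCCCO[Si](C)(C)C(C)(C)C | intermediate
9 | (E)-16-[(tert-butyldimethylsilyl)oxy]-3-methylhexadec-2-en-1-ol | OC/C=C(\C)CCCCCCCCCCCCCO[Si](C)(C)C(C)(C)C | intermediate
10 | (E)-3-methylhexadec-2-ene-1,16-diol | OC/C=C(\C)CCCCCCCCCCCCCO | intermediate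
11 | (E)-16-hydroxy-3-methylhexadec-2-enal | O=C/C=C(\C)CCCCCCCCCCCCCO | intermediate
12 | (R)-16-hydroxy-3-methylhexadecanal | O=CC[C@H](C)CCCCCCCCCCCCCO | intermediate
13 | (R)-16-hydrazinylidene-14-methylhexadecan-1-ol (hydrazone of 12) | NN=CC[C@H](C)CCCCCCCCCCCCCO | intermediate
14 | (S)-14-methylhexadecan-1-ol | CC[C@H](C)CCCCCCCCCCCCCO | intermediate
15 | 2,3-dihydroxybenzoic acid | OC(=O)c1cccc(O)c1O | starting material
16 | benzyl 2,3-bis(benzyloxy)benzoate | O=C(OCc1ccccc1)c1cccc(OCc2ccccc2)c1OCc1ccccc1 | intermediate
17 | 2,3-bis(benzyloxy)benzoic acid | OC(=O)c1cccc(OCc2ccccc2)c1OCc1ccccc1 | intermediate
18 | (S)-14-methylhexadecyl 2,3-bis(benzyloxy)benzoate | CC[C@H](C)CCCCCCCCCCCCCOC(=O)c1cccc(OCc2ccccc2)c1OCc1ccccc1 | intermediate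
19 | Gentiside C, (S)-14-methylhexadecyl 2,3-dihydroxybenzoate | CC[C@H](C)CCCCCCCCCCCCCOC(=O)c1cccc(O)c1O | target

**Step count and risk**

Total step count: 12. Longest linear sequence: 10 (steps 1 to 8, then 11 and 12); steps 9 and 10 are the short branch to the protected acid.

Step 7 (key step).
- What may go wrong: slow or absent turnover, because a sixteen-carbon enal reaches the active site only at very low aqueous concentration. Enantiopurity may erode through E-to-Z isomerisation of 11 in the buffer, since the Z isomer is reduced to the opposite enantiomer by enzymes of this type. Contaminating dehydrogenases may reduce the carbonyl group, and the chosen enzyme may bind the substrate in the flipped mode.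
- Fallback: it sets out from 9 and returns to the route at 14. Hydroxyl-directed asymmetric hydrogenation of the allylic alcohol with Ru(OAc)2[(S)-BINAP] under H2 pressure in MeOH (the geraniol-to-citronellol type of reduction) should give (R)-16-[(tert-butyldimethylsilyl)oxy]-3-methylhexadecan-1-ol F1. Tosylation with TsCl and pyridine gives (R)-16-[(tert-butyldimethylsilyl)oxy]-3-methylhexadecyl 4-methylbenzenesulfonate F2. Hydride displacement with LiBHEt3 in THF gives (S)-tert-butyldimethyl[(14-methylhexadecyl)oxy]silane F3, and TBAF releases 14. Steps 5 to 8 are bypassed.

Step 8.
- What may go wrong: azine formation and base-induced aldol condensation of the alpha-unbranched aldehyde before hydrazone formation is complete, and loss of material at the high temperature of the decomposition.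
- Fallback: it sets out from 12 and returns at 14. Thioacetalisation with ethane-1,2-dithiol and BF3·OEt2 in CH2Cl2 gives (R)-15-(1,3-dithiolan-2-yl)-14-methylpentadecan-1-ol F4, which Raney Ni in EtOH desulfurises (Mozingo reduction) to 14 under neutral conditions.

Step 4.
- What may go wrong: incomplete capture of the alkenyl–aluminium bond by the sluggishly depolymerising paraformaldehyde, leading to protonolysis to the 1,1-disubstituted alkene. Regioselectivity of the methylalumination may also drop if the silyl ether ties up the aluminium reagent.
- Fallback: it sets out from 6 and returns at 9. The same methylalumination gives 7, which is acylated directly with ethyl chloroformate to ethyl (E)-16-[(tert-butyldimethylsilyl)oxy]-3-methylhexadec-2-enoate F5, a trapping that needs no aluminate. Reduction with i-Bu2AlH in CH2Cl2 at −78 °C gives 9.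

Step 2.
- What may go wrong: competing alkylation through the allenyl terminus of 4, giving a silylallene, or slow substitution of the bromide accompanied by elimination.
- Fallback: it sets out from 2 and returns at 6. Alkylation of 1-propynyllithium in THF/DMPU, where only the acetylide carbon can attack, gives tert-butyldimethyl(pentadec-13-yn-1-yloxy)silane F6, and TBAF gives pentadec-13-yn-1-ol F7. The alkyne zipper isomerisation with KH in 1,3-diaminopropane moves the triple bond one position to the chain end and gives pentadec-14-yn-1-ol F8, and silylation as in step 1 gives 6.

**Further compounds**

F1 | step 7 | (R)-16-[(tert-butyldimethylsilyl)oxy]-3-methylhexadecan-1-ol | OCC[C@H](C)CCCCCCCCCCCCCO[Si](C)(C)C(C)(C)C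
F2 | step 7 | (R)-16-[(tert-butyldimethylsilyl)oxy]-3-methylhexadecyl 4-methylbenzenesulfonate | Cc1ccc(cc1)S(=O)(=O)OCC[C@H](C)CCCCCCCCCCCCCO[Si](C)(C)C(C)(C)C
F3 | step 7 | (S)-tert-butyldimethyl[(14-methylhexadecyl)oxy]silane | CC[C@H](C)CCCCCCCCCCCCCO[Si](C)(C)C(C)(C)C
F4 | step 8 | (R)-15-(1,3-dithiolan-2-yl)-14-methylpentadecan-1-ol | C1CSC(S1)C[C@H](C)CCCCCCCCCCCCCO
F5 | step 4 | ethyl (E)-16-[(tert-butyldimethylsilyl)oxy]-3-methylhexadec-2-enoate | CCOC(=O)/C=C(\C)CCCCCCCCCCCCCO[Si](C)(C)C(C)(C)C
F6 | step 2 | tert-butyldimethyl(pentadec-13-yn-1-yloxy)silane | CC#CCCCCCCCCCCCCO[Si](C)(C)C(C)(C)C
F7 | step 2 | pentadec-13-yn-1-ol | CC#CCCCCCCCCCCCCO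
F8 | step 2 | pentadec-14-yn-1-ol | C#CCCCCCCCCCCCCCO
A1 | alternative 1 | (R)-tert-butyldimethyl{[14-(4,4,5,5-tetramethyl-1,3,2-dioxaborolan-2-yl)pentadecyl]oxy}silane | C[C@@H](B1OC(C)(C)C(C)(C)O1)CCCCCCCCCCCCCO[Si](C)(C)C(C)(C)C
A2 | alternative 1 | tert-butyldimethyl{[13-(4,4,5,5-tetramethyl-1,3,2-dioxaborolan-2-yl)tridecyl]oxy}silane | CC1(C)OB(CCCCCCCCCCCCCO[Si](C)(C)C(C)(C)C)OC1(C)C
A3 | alternative 1 | ethyl 2,4,6-triisopropylbenzoate | CCOC(=O)c1c(C(C)C)cc(C(C)C)cc1C(C)C
A4 | alternative 2 | methyl (S)-14-methylhexadecanoate | CC[C@H](C)CCCCCCCCCCCCC(=O)OC
A5 | alternative 2 | (S)-4-methylhexanoic acid | CC[C@H](C)CCC(O)=O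
A6 | alternative 2 | 12-methoxy-12-oxododecanoic acid | COC(=O)CCCCCCCCCCC(O)=O
A7 | alternative 3 | (S,E)-16-[(tert-butyldimethylsilyl)oxy]-3-methylhexadec-4-enal | O=CC[C@H](C)/C=C/CCCCCCCCCCCO[Si](C)(C)C(C)(C)C
A8 | alternative 3 | tert-butyldimethyl{[(S,E)-12-(vinyloxy)pentadec-13-en-1-yl]oxy}silane | C=CO[C@@H](CCCCCCCCCCCO[Si](C)(C)C(C)(C)C)/C=C/C
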